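Coupling partner to starting material runs from 0.320 in Tuesday's to 4.00 in Wednesday's, and you change nothing else.

| flask | starting material | coupling partner | free catalyst | temperature | remark | time |
|---|---|---|---|---|---|---|
| noon | 38 mM | 25 mM | 1.2 mM | −20 °C | run made earlier |  |
| Sunday's | 25 mM | 25.0 mM | 1.2 mM | −20 °C |  | 80 min |
| Wednesday's | 25 mM | 100 mM | 1.2 mM | −20 °C |  | 80 min |
| Saturday's | 25 mM | 12.0 mM | 1.2 mM | −20 °C |  | 80 min |
| Tuesday's | 25 mM | 8.00 mM | 1.2 mM | −20 °C |  | 80 min |
| Friday's | 25 mM | 15.0 mM | 1.2 mM | −20 °C |  | 80 min |
| Monday's | 25 mM | 50.0 mM | 1.2 mM | −20 °C |  | 80 min |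

noon run (percent of the starting material charged)

| time / min | target / % | over-reaction product / % | side product / % |
|---|---|---|---|
| 3.00 | 0 | 2 | 0 |
| 10.0 | 9 | 1 | 2 |
| 15.0 | 15 | 0 | 0 |
| 25.0 | 25 | 1 | 0 |
| 40.0 | 28 | 1 | 4 |
| 50.0 | 36 | 8 | 1 |

(each reading ± 1.5 percentage points)



- all flasks from highest to lowest share of target in all that became target or over-reaction product or side product, at 80 min (Sunday's / Wednesday's / Saturday's / Tuesday's / Friday's / Monday's)
- the share of target in all that became target or over-reaction product or side product of the flask you put first, at 80 min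
- the share of target in all that became target or over-reaction product or side product of the flask you put last, at 80 min

Here is my bench rule. I take both by-products to come from target, so losses grow with the target standing in the flask. The last noon reading gives the loss per target, by-products over target for each mM of target, called λ:

λ = 0.0183 mM⁻¹

This is a reading, and its readings scatter by 1.5 percentage points. At this temperature and catalyst charge, the rule is then:

share = 1 / (1 + λ[target])

But [target] depends on the share, so you go round twice.

First you need the amount made. I take one coupling partner per product, and equal fractions lost in equal times, whatever the charge. On that reckoning, the noon run puts the part of a coupling partner charge left at 80 min at: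

left = 15.8 %

By this reckoning, Tuesday's makes 6.73 mM of products:

round one: 89.0 %
round two: 90.1 %

Now the border. Multiply the charge ratio by the part used. Sunday's gives 0.842, which is below one. Monday's gives 1.68, which is above it. So in Monday's and Wednesday's, starting material is the limiting reagent, and I cap the amount made at 25 mM:

round one: 68.6 %
round two: 76.1 %

The rule has no clock past that border, so those two tie. I rank Tuesday's, Saturday's, Friday's, Sunday's, then Monday's and Wednesday's level.

The forecast differs, with Friday's > Saturday's > Sunday's > Tuesday's > Monday's > Wednesday's, 82 % and 38 %, holding that “The optimum is broad, about 82% at 12–25 mM”.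

The flasks give Tuesday's > Saturday's > Friday's > Sunday's > Monday's > Wednesday's, with 90.9 % first and 65.8 % last.

    target + released group → side product (k = 0.00290 M⁻¹ s⁻¹, Ea = 50.0 kJ mol⁻¹)
    catalyst intermediate A ⇌ released group + catalyst intermediate B (K = 0.0770 M, k = 0.0620 s⁻¹, Ea = 57.0 kJ mol⁻¹, ΔH = −81.0 kJ mol⁻¹)
    catalyst intermediate C → free catalyst + target (k = 0.0220 s⁻¹, Ea = 66.0 kJ mol⁻¹)
    coupling partner + free catalyst + target → free catalyst + over-reaction product (k = 5.90 M⁻² s⁻¹, Ea = 36.0 kJ mol⁻¹)
    coupling partner + free catalyst → catalyst intermediate A (k = 0.380 M⁻¹ s⁻¹, Ea = 48.0 kJ mol⁻¹)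
    starting material + catalyst intermediate B → catalyst intermediate C (k = 10.0 M⁻¹ s⁻¹, Ea = 35.0 kJ mol⁻¹)
    (constants at −20 °C)

In Wednesday's, over-reaction product stands at 17.1 % at 50 min and at 17.1 % at 80.0 min, while side product goes from 8.87 % to 17.1 %. Put Wednesday's target of 65.8 % into the rule and you get 76.9 %, against 65.8 %. Friday's target of 40.8 % gives 84.3 %, against 84.6 %.

(The earlier runs and the new flask are simulated on assumed constants; scatter was added.)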